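**Retrosynthetic overview** (ring A = pyranone, ring B = carbocycle)
1. The C5 carbinol, the only stereocentre, is set last by asymmetric transfer hydrogenation of the 4,5-dione.
2. Ring B is bought as cyclohexane-1,3-dione; ring A is the only ring formed, by C-acylation of the dione with a C20 2-ynoic acid and 6-endo closure of the enol oxygen onto the ynone.
3. Key C–C bond C2–C1′: the propiolic acid dianion, a β-acyl carbanion (d3 synthon, the future pyranone C2 with its polarity reversed), is alkylated by the C17 (Z)-alkenyl bromide, joining two carbons that are both electrophilic in normal reactivity.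
4. The bromide comes from 12-bromododecanal and a pentylidene ylide by Z-selective Wittig olefination.

Assumption: the SMILES is read as (5S,12′Z); the four starting materials are taken as catalogue chemicals.

**Step 1**
Reactants: 1 12-bromododecan-1-ol
Product: 2 12-bromododecanal
Conditions: TEMPO (10 mol %), PhI(OAc)2 (1.1 equiv), CH2Cl2, rt
Reagents that add atoms: none
Why: TEMPO/oxoammonium oxidation of a primary alcohol stops at the aldehyde and leaves the primary bromide untouched.

**Step 2**
Reactants: 2 12-bromododecanal; 3 pentyltriphenylphosphonium bromide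
Product: 5 (Z)-17-bromoheptadec-5-ene, via pentylidenetriphenylphosphorane 4 (not isolated)
Conditions: 3, NaN(SiMe3)2, THF, 0 °C; then 2, −78 °C → rt
Reagents that add atoms: none
Why: Salt-free Wittig olefination of an unstabilised ylide gives the Z-alkene under kinetic control (about 95:5 Z:E expected), and the primary bromide is not alkylated at −78 °C.

**Step 3** (key step)
Reactants: 5 (Z)-17-bromoheptadec-5-ene; 6 propiolic acid
Product: 9 (Z)-icos-15-en-2-ynoic acid, via dilithium propiolate 7 (not isolated), via lithium (Z)-icos-15-en-2-ynoate 8 (not isolated)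
Conditions: 6 (1.5 equiv), n-BuLi (2 equiv per 6), THF/HMPA, −78 °C; then 5, −78 °C → rt; 1 M HCl work-up
Reagents that add atoms: none
Why: Acetylide alkylation (SN2) of the propiolic acid dianion, whose carbanion is the β-carbon of an acrylate-type acceptor (a homoenolate-type d3 synthon at the alkyne oxidation level); this carbon becomes the normally electrophilic C2 of the pyranone and displaces the primary bromide in the dipolar medium.

**Step 4**
Reactants: 9 (Z)-icos-15-en-2-ynoic acid; 10 cyclohexane-1,3-dione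
Product: 13 2-[(Z)-heptadec-12-en-1-yl]-7,8-dihydro-4H-chromene-4,5(6H)-dione, via enol ester 11 (not isolated), via triketone 12 (not isolated)
Conditions: DCC (1.1 equiv), DMAP (0.3 equiv), Et3N (1.2 equiv), CH2Cl2, 0 °C → rt, 24 h
Reagents that add atoms: none
Why: Steglich-type O-acylation of the dione enol, DMAP-mediated O→C acyl shift (the standard entry to 2-acylcyclohexane-1,3-diones) and amine-promoted 6-endo-dig oxa-Michael closure of the enol oxygen onto the ynone build ring A; no stereocentre is formed.

**Step 5**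
Reactants: 13 2-[(Z)-heptadec-12-en-1-yl]-7,8-dihydro-4H-chromene-4,5(6H)-dione
Product: 14 (S)-2-[(Z)-heptadec-12-en-1-yl]-5-hydroxy-5,6,7,8-tetrahydro-4H-chromen-4-one
Conditions: RuCl(p-cymene)[(S,S)-TsDPEN] (2 mol %), HCO2H/Et3N 5:2, CH2Cl2, 30 °C; neutral work-up
Reagents that add atoms: none
Why: Noyori–Ikariya asymmetric transfer hydrogenation, in which the fused pyranone takes the aryl role of 1-tetralone or 4-chromanone, so the (S,S)-catalyst should give the (5S)-alcohol by analogy; the pyranone C4=O (doubly vinylogous ester) and the isolated Z-alkene are not reduced.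

**Compound list**
1 | 12-bromododecan-1-ol | OCCCCCCCCCCCCBr | starting material
2 | 12-bromododecanal | O=CCCCCCCCCCCCBr | intermediate
3 | pentyltriphenylphosphonium bromide | CCCCC[P+](c1ccccc1)(c1ccccc1)c1ccccc1.[Br-] | starting material
4 | pentylidenetriphenylphosphorane | CCCCC=P(c1ccccc1)(c1ccccc1)c1ccccc1 | intermediate (not isolated)
5 | (Z)-17-bromoheptadec-5-ene | CCCC/C=C\CCCCCCCCCCCBr | intermediate
6 | propiolic acid (prop-2-ynoic acid) | C#CC(=O)O | starting material
7 | dilithium propiolate (C,O-dianion of 6) | [Li]C#CC(=O)O[Li] | intermediate (not isolated)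
8 | lithium (Z)-icos-15-en-2-ynoate | CCCC/C=C\CCCCCCCCCCCC#CC(=O)[O-].[Li+] | intermediate (not isolated)
9 | (Z)-icos-15-en-2-ynoic acid | CCCC/C=C\CCCCCCCCCCCC#CC(=O)O | intermediate
10 | cyclohexane-1,3-dione | O=C1CCCC(=O)C1 | starting material
11 | 3-oxocyclohex-1-en-1-yl (Z)-icos-15-en-2-ynoate | CCCC/C=C\CCCCCCCCCCCC#CC(=O)OC1=CC(=O)CCC1 | intermediate (not isolated)
12 | 2-[(Z)-icos-15-en-2-ynoyl]cyclohexane-1,3-dione, drawn as its enol | CCCC/C=C\CCCCCCCCCCCC#CC(=O)C1=C(O)CCCC1=O | intermediate (not isolated)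
13 | 2-[(Z)-heptadec-12-en-1-yl]-7,8-dihydro-4H-chromene-4,5(6H)-dione | CCCC/C=C\CCCCCCCCCCCc1cc(=O)c2c(o1)CCCC2=O | intermediate
14 | (S)-2-[(Z)-heptadec-12-en-1-yl]-5-hydroxy-5,6,7,8-tetrahydro-4H-chromen-4-one | CCCC/C=C\CCCCCCCCCCCc1cc(=O)c2c(o1)CCC[C@@H]2O | target

**Totals**
Total steps: 5. Longest linear sequence: 5 (1 → 2 → 5 → 9 → 13 → 14). No protecting groups are used.

**Steps most likely to fail**

Step 3. The dianion is a weak, poorly soluble nucleophile; low conversion or E2 loss of the bromide is possible. The fallback keeps the same polarity-reversed C3 unit but uses it as a neutral, masked acetylide. It sets out from 5. Commercial triethyl orthopropiolate is lithiated (n-BuLi, THF, −78 °C) to lithium 3,3,3-triethoxyprop-1-yn-1-ide F1. F1 is alkylated by 5 (THF/HMPA, −78 °C → rt) to the orthoester (Z)-1,1,1-triethoxyicos-15-en-2-yne F2. Dilute aqueous acid turns F2 into ethyl (Z)-icos-15-en-2-ynoate F3. LiOH (THF/H2O) gives salt 8, and acidification returns to the route at 9.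

Step 4. The O→C acyl shift of an ynoyl group could be undercut by conjugate addition of DMAP or of the dione carbon to the ynoate, which would give the isomeric 2-pyranone. The fallback makes the C4–C4a bond by direct C-acylation of a carbanion equivalent of the dione. It sets out from 9, which is converted (EDC·HCl, MeNHOMe·HCl, i-Pr2NEt, CH2Cl2) into the Weinreb amide (Z)-N-methoxy-N-methylicos-15-en-2-ynamide F4. Commercial 1,5-dimethoxycyclohexa-1,4-diene is deprotonated between its two enol ethers (t-BuLi, THF/HMPA, −78 °C) to 6-lithio-1,5-dimethoxycyclohexa-1,4-diene F5. F5 adds to F4 to give (Z)-1-(2,6-dimethoxycyclohexa-2,5-dien-1-yl)icos-15-en-2-yn-1-one F6. 1 M HCl in THF hydrolyses both enol ethers, returning to the route at triketone 12, which closes to 13 in the same acid.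

Step 5. The C5 ketone is a deactivated vinylogous ester next to a Lewis-basic pyranone oxygen, so rate and ee are not assured, and the facial sense rests on analogy. The fallback separates reduction from stereocontrol. It sets out from 13, which is reduced with NaBH4 and CeCl3·7H2O (MeOH, −20 °C) to rac-2-[(Z)-heptadec-12-en-1-yl]-5-hydroxy-5,6,7,8-tetrahydro-4H-chromen-4-one F7. Kinetic resolution of F7 with Candida antarctica lipase B and vinyl acetate (MTBE, 30 °C) acetylates the (R)-enantiomer to (R)-2-[(Z)-heptadec-12-en-1-yl]-4-oxo-5,6,7,8-tetrahydro-4H-chromen-5-yl acetate F8. The unreacted (S)-alcohol is 14, separated by chromatography (at most 50 % yield).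

**Further compounds**
F1 | step 3 | lithium 3,3,3-triethoxyprop-1-yn-1-ide | [Li]C#CC(OCC)(OCC)OCC
F2 | step 3 | (Z)-1,1,1-triethoxyicos-15-en-2-yne | CCCC/C=C\CCCCCCCCCCCC#CC(OCC)(OCC)OCC
F3 | step 3 | ethyl (Z)-icos-15-en-2-ynoate | CCCC/C=C\CCCCCCCCCCCC#CC(=O)OCC
F4 | step 4 | (Z)-N-methoxy-N-methylicos-15-en-2-ynamide | CCCC/C=C\CCCCCCCCCCCC#CC(=O)N(C)OC
F5 | step 4 | 6-lithio-1,5-dimethoxycyclohexa-1,4-diene | [Li]C1C(OC)=CCC=C1OC
F6 | step 4 | (Z)-1-(2,6-dimethoxycyclohexa-2,5-dien-1-yl)icos-15-en-2-yn-1-one | CCCC/C=C\CCCCCCCCCCCC#CC(=O)C1C(OC)=CCC=C1OC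
F7 | step 5 | rac-2-[(Z)-heptadec-12-en-1-yl]-5-hydroxy-5,6,7,8-tetrahydro-4H-chromen-4-one | CCCC/C=C\CCCCCCCCCCCc1cc(=O)c2c(o1)CCCC2O
F8 | step 5 | (R)-2-[(Z)-heptadec-12-en-1-yl]-4-oxo-5,6,7,8-tetrahydro-4H-chromen-5-yl acetate | CCCC/C=C\CCCCCCCCCCCc1cc(=O)c2c(o1)CCC[C@H]2OC(C)=O
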